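All runs are calculated from invented constants, and the scatter is random.

Minutes before the catalyst works cost the intermediate little, so I count lifetimes of the intermediate instead of minutes.

all flasks: impurity 0.76 mM
- Thursday's: substrate 0.30 M; precatalyst 0.5 mol%; run made earlier
- Sunday's: substrate 0.30 M; precatalyst 0.25 mol%; run made earlier
- Friday's: substrate 0.30 M; precatalyst 0.38 mol%; run made earlier
- Wednesday's: substrate 0.15 M; precatalyst 0.5 mol%; run made earlier
- oak: substrate 0.30 M; precatalyst 0.5 mol%; a closed flask charged with all of it at once and left for 15 min; time 15 min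
- elm: substrate 0.30 M (fed, over 12.0 min); precatalyst 0.5 mol%; a stirred flask in which substrate is dosed at a steady rate over 12.0 min without added volume, worked up at 15 min; time 15 min
- birch: substrate 0.30 M; precatalyst 0.5 mol%; one stirred flow tank at steady state, fed with the mixture as stated, mean residence time 15 min

| run | time / min | intermediate / % | product / % |
|---|---|---|---|
| Thursday's | 1.33 | 73.3 | 1.1 |
| Thursday's | 2.00 | 85.6 | 2.1 |
| Thursday's | 3.00 | 90.4 | 4.8 |
| Thursday's | 4.00 | 87.6 | 11.2 |
| Thursday's | 6.00 | 77.0 | 23.0 |
| Thursday's | 10.0 | 56.0 | 44.5 |
| Thursday's | 15.0 | 37.1 | 63.6 |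
| Sunday's | 0.667 | 49.8 | 0.3 |
| Sunday's | 2.00 | 86.2 | 0.1 |
| Sunday's | 3.00 | 94.2 | 1.2 |
| Sunday's | 5.00 | 98.5 | 1.1 |
| Sunday's | 8.00 | 98.0 | 2.1 |
| Sunday's | 10.0 | 97.6 | 3.2 |
| Sunday's | 12.0 | 96.4 | 3.8 |
| Friday's | 1.00 | 63.5 | 0 |
| Friday's | 1.33 | 73.5 | 0.8 |
| Friday's | 2.00 | 86.9 | 1.1 |
| Friday's | 3.00 | 92.6 | 1.4 |
| Friday's | 5.00 | 93.0 | 6.5 |
| Friday's | 8.00 | 82.1 | 17.2 |
| Friday's | 12.0 | 69.9 | 29.4 |
| Wednesday's | 1.00 | 63.7 | 0 |
| Wednesday's | 2.00 | 85.5 | 1.4 |
| Wednesday's | 3.00 | 94.7 | 0.9 |
| Wednesday's | 6.00 | 97.8 | 2.7 |
| Wednesday's | 12.0 | 97.1 | 2.9 |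

(scatter of a reading: 0.5 percentage points)

- the stated concentrations are those of everything mixed, before any reaction; amounts are the same in each set-up
- the feed brings no volume worth counting
- the earlier runs were made in a closed, stirred flask

1. the set-up with the highest amount of intermediate at the outlet or at the end, in percent of the substrate put in ("none" if the first two lie within 2 percentage points) (oak / elm / birch / none)
2. amount of intermediate at the outlet or at the end, in percent of the substrate put in, oak
3. amount of intermediate at the outlet or at the end, in percent of the substrate put in, elm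
4. amount of intermediate at the outlet or at the end, in percent of the substrate put in, birch

Substrate becomes intermediate with a rate constant of about 1.01 /min, read from Wednesday's run. Later, intermediate falls pseudo-first-order: between 6.00 min and 15.0 min on Thursday it goes from 77.0% to 37.1%, a constant of 0.0811 /min. I define the excess as c(precatalyst) − c(impurity). On Thursday it is 0.740 mM, on Friday 0.380 mM, where the constant reads 0.0402 /min. On Sunday the 0.750 mM of precatalyst lies below the impurity, and product reaches 3.8% at 12.0 min. So I carry the loss constant per unit of excess, 0.110 /mM/min; Friday's reads 0.106 /mM/min. A portion's count is this constant times the excess times its minutes after the lag, and exp(−count) of it survives. Thursday's line, run back to the full charge, puts the lag at 2.78 min.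

Oak repeats Thursday: its count is 0.992, which returns 37.1% by construction. In elm, I take intermediate to arrive evenly over the feed, one substrate lifetime late, so the last portion's count is 0.163; averaging survival over arrivals gives me 54.7%. In birch, I take 83.1% of the tank's contents as older than the lag, so the constant becomes 0.0674 /min, and the tank balance gives 46.7%.

The forecast names elm, since “late-fed substrate has less time to convert”: oak 37.2% (36.3% to 38.1%), elm 54.3% (51.5% to 57%), birch 47% (42% to 50%). My birch figure comes by another route, through ages in the tank rather than an activated fraction.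

The flasks give oak 36.9%, elm 54.5% and birch 47.7%, so elm leads.

    substrate → intermediate (k = 0.0170 /s)
    free catalyst + intermediate → free catalyst + product (k = 3.80 /M/s)
    precatalyst ⇌ free catalyst (K = 0.940, k = 0.00700 /s)
    free catalyst + impurity → spent catalyst (k = 360 /M/s)

The forecast stands at this loading, but oak's answer has moved by 5 points at 0.47 mol% and at 0.53 mol% of precatalyst. The same flask as oak with 0.85 mol% of precatalyst has an excess of 1.79 mM, a count of 2.40 and so 9.09% by my reckoning; that flask ends with 7.97% intermediate.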